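5 shares are asked, and I want one number to answer them.

| flask | substrate | first nucleophile | capture agent | solid second nucleophile | temperature | remark | time |
|---|---|---|---|---|---|---|---|
| west | 0.078 M | 1.1 equiv | 0.078 M | 0.70 equiv | 20 °C | run made earlier |  |
| south-east | 0.078 M | 1.1 equiv | 0.078 M | 0.98 equiv | 31 °C | run made earlier |  |
| north | 0.078 M | 1.1 equiv | 0.078 M | 1.5 equiv | 20 °C | run made earlier |  |
| south | 0.078 M | 1.1 equiv | 0.039 M | 0.70 equiv | 31 °C | run made earlier |  |
| zeta | 0.078 M | 1.10 equiv (fed, over 25 min) | 0.0780 M | 0.700 equiv | 25 °C | all else is in the flask from the start; the feed brings no volume worth counting | 40 min |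
| delta | 0.078 M (fed, over 2.5 min) | 1.10 equiv | 0.0780 M | 0.700 equiv | 25 °C | all else is in the flask from the start; the feed brings no volume worth counting | 40 min |
| theta | 0.078 M (fed, over 25 min) | 1.10 equiv | 0.0780 M | 0.700 equiv | 25 °C | all else is in the flask from the start; the feed brings no volume worth counting | 40 min |
| gamma | 0.078 M (fed, over 25 min) | 1.10 equiv | 0.0780 M | 0.700 equiv |  | the addition at 5 °C, then warmed to 25 °C; the feed brings no volume worth counting | 40 min |
| epsilon | 0.078 M | 1.10 equiv | 0.0780 M | 0.700 equiv |  | everything together at the start at 5 °C, warmed to 25 °C at 25 min | 40 min |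

- west (time / min: target / %, other capture product / %): 3.00: 9, 9; 5.00: 8, 16; 8.00: 11, 22; 12.0: 14, 32; 15.0: 19, 32; 25.0: 22, 43; 40.0: 31, 54
- south-east (time / min: target / %, other capture product / %): 6.00: 17, 33; 15.0: 27, 52; 20.0: 29, 56; 30.0: 31, 58; 40.0: 31, 59; 50.0: 33, 61
- north (time / min: target / %, other capture product / %): 4.00: 7, 12; 6.00: 9, 21; 8.00: 10, 26; 15.0: 17, 45; 20.0: 15, 50; 30.0: 16, 64; 50.0: 22, 68
- south (time / min: target / %, other capture product / %): 4.00: 14, 19; 12.0: 30, 43; 20.0: 35, 44; 30.0: 37, 52; 50.0: 37, 56

(standard deviation of a reading: 1.5 percentage points)

- the flask with the highest share of target in target plus other capture product ("all alike" if they lie within 1.5 percentage points) (zeta / delta / theta / gamma / epsilon / all alike)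
- share of target in target plus other capture product at the end, zeta
- share of target in target plus other capture product at the end, delta
- share of target in target plus other capture product at the end, theta
- share of target in target plus other capture product at the end, gamma
- share of target in target plus other capture product at the end, epsilon

- at the start none of the solid second nucleophile is in solution

I treat target and other capture product as rivals for one precursor, each taking it in proportion to its nucleophile. The odds of other capture product per target are then a selectivity factor times mean second nucleophile over mean first nucleophile. The last reading of west gives odds of 1.74 and that of south 1.51, with the same ratio of nucleophile charges, at temperatures either side of 25 °C, though south holds 0.039 M of capture agent against 0.078 M in west. Their mean, 1.63, is my batch odds, the other capture product made per target with both nucleophiles charged from the start. That means a share of 38.1%.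

Is one number enough? Scaling west by its solid charge predicts 3.73 for north, whose last reading gives 3.09, so proportion overshoots this change of charge.

I reckon that feeding substrate leaves the nucleophile ratio alone, so delta and theta both keep 38.1%. Zeta differs: its first nucleophile is fed steadily over 25 min, so the amount fed, consumption set aside, averages 68.8% of charge over 40 min. Its odds become 2.37, a share of 29.7%. The mean may flatter zeta: batch west had made 54.1% of the products of its last reading by 12.0 min, earlier than the feed in zeta ends, so I expect somewhat less. The last share read in west, at 20 °C, is lower than in south, at 31 °C, though their capture agent differs too, so I put the cold-started gamma and epsilon below 38.1%.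

The forecast names delta, with zeta 32%, delta 37%, theta 31%, gamma 32% and epsilon 34%, holding that “Slow feeds let the solid dissolve ahead of the intermediate”. On theta we part: I have 38.1%.

The flasks give delta as the highest, with zeta 28.6%, delta 39.3%, theta 37.7%, gamma 34.7% and epsilon 34.1%.

    substrate ⇌ open intermediate (K = 0.0470, k = 0.00460 s⁻¹, Ea = 76.0 kJ mol⁻¹, ΔH = −8.00 kJ mol⁻¹)
    first nucleophile + open intermediate → target (k = 0.170 M⁻¹ s⁻¹, Ea = 61.0 kJ mol⁻¹)
    second nucleophile + open intermediate → other capture product (k = 0.640 M⁻¹ s⁻¹, Ea = 44.0 kJ mol⁻¹)
    open intermediate + capture agent → trapped intermediate (k = 0.0130 M⁻¹ s⁻¹, Ea = 43.0 kJ mol⁻¹)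
    solid second nucleophile ⇌ second nucleophile, rate k5*(cs5 - [second nucleophile]) while solid is left; crystals form when [second nucleophile] > cs5 (solubility = 0.0700 M, k = 0.00930 s⁻¹)
    open intermediate → side product (k = 9.50 × 10⁻⁴ s⁻¹, Ea = 92.0 kJ mol⁻¹)
    (constants at 25 °C)

Theta ends 6.7 percentage points above the forecast. Dosed over 2.50 min instead of 25 min, theta gives 39.3%, and the share 38.1% from my batch odds of 1.63 lies below that and above the 37.7% of the slow feed.

Now zeta with 1.90 equiv of first nucleophile: scaling its odds by the charge gives 1.37, a share of 42.2%. The computed flask gives 37.4%, less than that, so the proportion again overshoots, as it did in north.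

The runs stem from a simulated flask with made-up constants, noise included.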